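- The number to carry to this flask is its loss number N = 2.58: the substrate charge divided by the crossover concentration, the c(substrate) at which a way to target, first-order in substrate, and a way elsewhere, second-order in substrate, use substrate equally fast.

| flask | substrate | gas phase | remark | time |
|---|---|---|---|---|
| Friday's | 0.070 M | 1.9 mM (held) | run made earlier |  |
| Wednesday's | 0.11 M | 1.9 mM (held) | run made earlier |  |
| flask | 0.050 M | 1.9 mM (held) |  | 15 d |

- Friday's (time / d: target / %, substrate / %): 1.25: 8.0, 21.0; 2.00: 14.3, 13.8; 4.00: 21.0, 6.0; 6.00: 22.2, 2.9; 10.0: 17.9, 1.1
- Wednesday's (time / d: target / %, substrate / %): 1.25: 5.5, 17.2; 2.00: 9.4, 9.9; 4.00: 13.7, 4.6; 6.00: 14.6, 0.4; 10.0: 14.0, 0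

(readings scatter by 1 percentage point)

- time, not beyond 15 d, at which the flask holds most target
- the amount of target, in percent of the substrate charged, at that time
- earliest time at which at least nineteen twentieths of that best amount are there, in d
- latest time at which they still are, in d

- at the start none of the gas phase is in solution

- You can see the second order in the runs: at 1.25 d, Wednesday's run has 17.2% of its charge left, less than the 21.0% of Friday's run, so the loss is not purely first-order.
- At the highest target reading, non-target over target is 3.50 in Friday's run and 5.85 in Wednesday's. I take this ratio as a rough reading of N, which gives crossover readings of 0.0200 M and 0.0188 M, with mean 0.0194 M.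
- As a rough rule, not a derived law, I take the highest share of target to be 1/(1 + N), so my reckoning for this flask is 27.9%.
- One number is not enough for the rest: both runs have their highest reading at 6.00 d although their charges differ, so N gives a height and no time.
- The forecast holds that “Peak yield scales roughly inversely with concentration”. It gives 26% (range 22% to 31%) at 5.5 d, below my figure, and a window from 3.5 d to 8 d.
- This flask peaks at 28.7% at 5.50 d, and its window runs from 4.10 d to 7.22 d, opening later than forecast.

    dissolved gas + target → over-reacted product (k = 8.68 × 10⁻⁴ M⁻¹ s⁻¹)
    substrate + dissolved gas → target (k = 0.00827 M⁻¹ s⁻¹)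
    substrate ⇌ dormant form (K = 0.379, k = 6.95 × 10⁻⁶ s⁻¹)
    2 substrate → self-condensation product (k = 1.86 × 10⁻⁴ M⁻¹ s⁻¹)
    dissolved gas → decomposed reagent (k = 7.09 × 10⁻⁶ s⁻¹)
    gas phase ⇌ dissolved gas, rate k6*(csat - [dissolved gas]) (kL = 4.31 × 10⁻⁵ s⁻¹)

- The peak of this flask, read back, gives N = 2.48 against the 2.58 reckoned. The neighbour flask at 0.12 M has N = 6.19, so the rule gives 13.9%, and that flask reaches 14.7%. In this flask at 4.87 d, the making of target uses substrate 11 times as fast as self-condensation does. Yet in this flask self-condensation product already holds 52.3% of the charge at 1.50 d and 60.0% at 5.50 d, against 28.7% target.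

The numbers in the tables are simulated for substances that don't exist, and the scatter is random.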